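You have two questions to answer, a time and an amount, and one earlier run to answer them from.

- teal: solid substrate 2 M; partner 0.60 equiv; protic impurity 0.60 M; run made earlier
- flask: solid substrate 2.0 M; partner 1.20 equiv; protic impurity 0.600 M; time 40 h

teal run (percent of the solid substrate charged): time / h: target / % = 0.833: 10; 2.00: 20; 4.00: 27; 10.0: 19; 25.0: 15

(scatter of a reading: 1.5 percentage points)

- time, not beyond 40 h, at which the flask holds most target
- the amount of target, in percent of the solid substrate charged, at that time

- as a solid, counted per litre of solution: solid substrate
- at the start none of the solid substrate is in solution

Count turnovers. After its peak reading, teal falls toward its last reading, the excess shrinking from 12 percentage points to 4 points in 6.00 h. I read from this a loss clock of 0.183 h⁻¹, the turnovers of target into loss per hour. Teal's first slope is 0.120 h⁻¹ of the charge. With twice the partner, I expect 0.240 h⁻¹ in the flask, where solid substrate is the limiting reagent, and I take this as a making clock on the whole charge. Two first-order clocks in series, neither running back, peak at the logarithm of their ratio over their difference, so my first estimate for the flask is 4.76 h, at 41.9%.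

The weak link is that making clock. Teal's slope drops to 0.0857 h⁻¹ in the next interval, which reads as a faster clock of 0.337 h⁻¹. With it my estimate for the flask moves to 3.96 h and 48.4%. I assume that the protic impurity takes its share of the solid substrate, so I commit to that time and 33.9%.

The forecast is later and higher than my reckoning: 9 h and 60%, holding that “target should keep rising until the solid or partner is nearly exhausted”.

The flask gives 3.19 h and 37.4%, which is 0.584 loss turnovers.

    dissolved substrate + partner → target (k = 0.360 M⁻¹ h⁻¹)
    target ⇌ isomer of the product (K = 2.70, k = 0.260 h⁻¹)
    solid substrate + protic impurity → quenched substrate (k = 2.40 M⁻¹ h⁻¹)
    solid substrate ⇌ dissolved substrate, rate k4*(cs4 - [dissolved substrate]) while solid is left; crystals form when [dissolved substrate] > cs4 (solubility = 1.20 M, k = 1.30 h⁻¹)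

By then the flask's solid substrate stands at 0%, with 28.1% quenched substrate and 17.1% dissolved substrate, while isomer of the product has reached 17.3%. Afterwards the turning of target into isomer of the product goes on: at 20.0 h the flask holds 19.6% target and 52.2% isomer of the product.

Now read the same flask at 3.0 d. The loss clock read from teal counts 7.32 turnovers by 40 h and 13.2 by then, so I expect target to sit where it stood at 40 h, 19.4%. The computed reading is 19.4%.

The runs stem from a simulated flask for substances that don't exist; the scatter is artificial.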